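## Retrosynthetic overview

1. The C15–O ester is cut last (Mitsunobu reaction with the Z acid 23), and the C12 acid is carried as a 2-(trimethylsilyl)ethyl ester. The acrylate comes from a 7β-acetyl group (enol triflate, carbonylation), and the acetyl group from a C7 ketone.
2. Ring A is closed second, by ring-closing metathesis at C3=C4, from a cyclohexane carrying a but-3-enyl chain on C10 and a 2-propenyl unit (C4, C15) on C5.
3. Ring B is closed first, in the key step: an enantioselective Diels–Alder reaction forms C5–C6 and C9–C10 from the diene C6=C7(OSi)–C8=C9 and the dienophile C5=C10.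
4. Enabling feature: in ring B (C5–C10) the edge C5–C10 carries the quaternary C10 (CH3, C1) and C5 (H, C4) trans to each other, and the C7 substituent is 1,4 to C10. With C1 as CHO this edge is an (E)-2-methyl enal, whose E geometry encodes the trans ring fusion and whose formyl group fixes the regiochemistry.
5. Order of ring formation: ring B (step 5), then ring A (step 9).

Key step: step 5

Remark on numbering: locants C1–C15 in names and text are those of the eudesmane skeleton of the target. Ring A is C1–C5 plus C10, ring B is C5–C10, C14 is the CH3 on C10, C15 is the CH2O carbon on C4, and C7 carries C11, which bears C12 (CO2H) and C13 (=CH2).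

Assumption: the (S)-configured oxazaborolidinium salt is taken to shield the face of the coordinated enal 5 that leads to the (1R,6S) adduct 8; if this dienophile shows the opposite facial sense, the (R)-catalyst is used and nothing else changes.

## Route

Step 1
Reactants: 1 2-methylidenepropane-1,3-diol
Product: 2 2-({[tert-butyl(diphenyl)silyl]oxy}methyl)prop-2-en-1-ol
Conditions: t-BuPh2SiCl (1 equiv), imidazole, diol 1 (3 equiv), CH2Cl2/DMF, 0 °C
Reagents that add atoms: tert-butyl(chloro)diphenylsilane, CC(C)(C)[Si](Cl)(c1ccccc1)c1ccccc1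
Why: Silyl ether formation on one of two equivalent primary hydroxyl groups should stop at the mono-ether because the symmetric diol is used in excess; no stereocenter is formed.

Step 2
Reactants: 2 2-({[tert-butyl(diphenyl)silyl]oxy}methyl)prop-2-en-1-ol
Product: 3 2-({[tert-butyl(diphenyl)silyl]oxy}methyl)prop-2-enal
Conditions: MnO2 (activated, excess), CH2Cl2, 25 °C
Reagents that add atoms: none
Why: MnO2 oxidation is selective for allylic alcohols and should stop at the 2-substituted acrolein; no stereocenter is formed.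

Step 3
Reactants: 3 2-({[tert-butyl(diphenyl)silyl]oxy}methyl)prop-2-enal; 4 2-(triphenyl-λ5-phosphanylidene)propanal
Product: 5 (2E)-4-({[tert-butyl(diphenyl)silyl]oxy}methyl)-2-methylpenta-2,4-dienal
Conditions: toluene, 80 °C
Reagents that add atoms: none
Why: Wittig olefination with the formyl-stabilised ylide should give the 2-methyl enal with E geometry (CHO and the C4 unit trans across the new C5=C10 bond), the geometry that later becomes the trans ring fusion.

Step 4
Reactants: 6 but-3-en-2-one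
Product: 7 (buta-1,3-dien-2-yloxy)tri(propan-2-yl)silane
Conditions: i-Pr3SiOTf, Et3N, CH2Cl2, 0 °C
Reagents that add atoms: tri(propan-2-yl)silyl trifluoromethanesulfonate, CC(C)[Si](OS(=O)(=O)C(F)(F)F)(C(C)C)C(C)C
Why: Soft enolisation and O-silylation of the enone (silyl enol ether formation) gives the 2-silyloxydiene, and the bulky silyl group should make the enol ether robust enough for steps 5–9; no stereocenter is formed.

Step 5
Reactants: 5 (2E)-4-({[tert-butyl(diphenyl)silyl]oxy}methyl)-2-methylpenta-2,4-dienal; 7 (buta-1,3-dien-2-yloxy)tri(propan-2-yl)silane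
Product: 8 (1R,6S)-6-(3-{[tert-butyl(diphenyl)silyl]oxy}prop-1-en-2-yl)-1-methyl-4-{[tri(propan-2-yl)silyl]oxy}cyclohex-3-ene-1-carbaldehyde
Conditions: (S)-oxazaborolidine from (S)-α,α-diphenylprolinol and o-tolylboronic acid (20 mol %), Tf2NH (20 mol %), CH2Cl2, −78 → −40 °C
Reagents that add atoms: none
Why: Concerted but asynchronous [4+2] cycloaddition (Diels–Alder reaction): the formyl group of 5 binds to the cationic boron of the chiral oxazaborolidinium salt (s-trans enal, formyl C–H···O contact), which lowers the LUMO of the C5=C10 bond, and the electron-rich diene 7 adds across it so that C5–C6 and C9–C10 form together. The closest known reaction type is the enantioselective Diels–Alder reaction of 2-(silyloxy)buta-1,3-dienes with 2-substituted acroleins under chiral oxazaborolidinium catalysis. Ring B is the only ring closed, as a six-membered carbocycle by intermolecular [4+2] closure, and both new bonds lie in it. The relative configuration of C5 and C10 (CHO and the 2-propenyl group trans, CH3 and H trans) follows from suprafacial addition to the E alkene, and the absolute configuration from the catalyst, whose aryl group shields one face of the bound enal. The step needs regioselectivity (C6, the nucleophilic diene terminus next to the silyloxy carbon, must bond to the β-carbon C5 so that the oxygen ends on C7, 1,4 to the quaternary C10) and site selectivity (the α,β-bond and not the remote 1,1-disubstituted alkene); the first is secured by the silyloxy group on C7 together with the formyl group on C10, the second by the fact that only the C5=C10 bond is directly conjugated to the coordinated carbonyl group. No endo/exo question arises, because the diene has no terminal substituent.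

Step 6
Reactants: 8 (1R,6S)-6-(3-{[tert-butyl(diphenyl)silyl]oxy}prop-1-en-2-yl)-1-methyl-4-{[tri(propan-2-yl)silyl]oxy}cyclohex-3-ene-1-carbaldehyde
Product: 9 1-[(1R,6S)-6-(3-{[tert-butyl(diphenyl)silyl]oxy}prop-1-en-2-yl)-1-methyl-4-{[tri(propan-2-yl)silyl]oxy}cyclohex-3-en-1-yl]but-3-en-1-ol (both carbinol epimers)
Conditions: allylmagnesium bromide, THF, −78 °C; aq. NH4Cl
Reagents that add atoms: allylmagnesium bromide, C=CC[Mg]Br
Why: Grignard addition to the aldehyde, the only carbonyl group, installs C2 and C3; the carbinol configuration is left uncontrolled on purpose because this oxygen is removed in step 8.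

Step 7
Reactants: 9 1-[(1R,6S)-6-(3-{[tert-butyl(diphenyl)silyl]oxy}prop-1-en-2-yl)-1-methyl-4-{[tri(propan-2-yl)silyl]oxy}cyclohex-3-en-1-yl]but-3-en-1-ol
Product: 10 O-{1-[(1R,6S)-6-(3-{[tert-butyl(diphenyl)silyl]oxy}prop-1-en-2-yl)-1-methyl-4-{[tri(propan-2-yl)silyl]oxy}cyclohex-3-en-1-yl]but-3-en-1-yl} 1H-imidazole-1-carbothioate
Conditions: 1,1'-thiocarbonyldiimidazole, DMAP (cat.), toluene, 80 °C
Reagents that add atoms: 1,1'-thiocarbonyldiimidazole, S=C(n1ccnc1)n1ccnc1
Why: Thioacylation of the secondary alcohol gives the radical-labile O-thiocarbonyl derivative needed for the Barton–McCombie deoxygenation under neutral conditions that should leave both silyl groups in place.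

Step 8
Reactants: 10 O-{1-[(1R,6S)-6-(3-{[tert-butyl(diphenyl)silyl]oxy}prop-1-en-2-yl)-1-methyl-4-{[tri(propan-2-yl)silyl]oxy}cyclohex-3-en-1-yl]but-3-en-1-yl} 1H-imidazole-1-carbothioate
Product: 11 {[(4R,5R)-4-(but-3-en-1-yl)-5-(3-{[tert-butyl(diphenyl)silyl]oxy}prop-1-en-2-yl)-4-methylcyclohex-1-en-1-yl]oxy}tri(propan-2-yl)silane
Conditions: Bu3SnH, AIBN (cat.), toluene, 100 °C
Reagents that add atoms: none
Why: Barton–McCombie deoxygenation: the stannyl radical adds to sulfur, β-scission gives the secondary C1 radical, and hydrogen transfer from Bu3SnH should outrun cyclisation because only 3-exo, 4-exo and 5-endo modes are open to this radical; C5 and C10 are not involved.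

Step 9
Reactants: 11 {[(4R,5R)-4-(but-3-en-1-yl)-5-(3-{[tert-butyl(diphenyl)silyl]oxy}prop-1-en-2-yl)-4-methylcyclohex-1-en-1-yl]oxy}tri(propan-2-yl)silane
Product: 12 (5R,10R)-15-{[tert-butyl(diphenyl)silyl]oxy}-7-{[tri(propan-2-yl)silyl]oxy}-11,12,13-trinoreudesma-3,7-diene
Conditions: second-generation Grubbs catalyst, [1,3-bis(2,4,6-trimethylphenyl)imidazolidin-2-ylidene]dichloro(benzylidene)(tricyclohexylphosphine)ruthenium (5 mol %), CH2Cl2, 40 °C
Reagents that add atoms: none
Why: Ring-closing metathesis between the monosubstituted alkene (C3) and the 1,1-disubstituted alkene (C4) closes the six-membered ring A with loss of ethene and leaves the trisubstituted C3=C4 bond carrying C15; the trans ring fusion follows from the C5 and C10 configurations set in step 5, and the hindered trisubstituted silyl enol ether should not take part.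

Step 10
Reactants: 12 (5R,10R)-15-{[tert-butyl(diphenyl)silyl]oxy}-7-{[tri(propan-2-yl)silyl]oxy}-11,12,13-trinoreudesma-3,7-diene
Product: 13 (5R,10R)-15-{[tert-butyl(diphenyl)silyl]oxy}-11,12,13-trinoreudesm-3-en-7-one
Conditions: 2 M HCl, THF, 25 °C
Reagents that add atoms: none
Why: Acid hydrolysis of the silyl enol ether (C-protonation, then loss of silicon from the oxocarbenium ion) unveils the C7 ketone, while the acid-stable tert-butyldiphenylsilyl ether should survive; no stereocenter is affected.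

Step 11
Reactants: 13 (5R,10R)-15-{[tert-butyl(diphenyl)silyl]oxy}-11,12,13-trinoreudesm-3-en-7-one
Product: 15 (5R,7R,10R)-15-{[tert-butyl(diphenyl)silyl]oxy}-13-noreudesm-3-en-11-one (7β-acetyl ketone), via methyl enol ether 14 (not isolated)
Conditions: (1-methoxyethyl)triphenylphosphonium chloride, KOt-Bu, THF, 0 → 25 °C; then 2 M HCl, THF, 25 °C
Reagents that add atoms: (1-methoxyethyl)triphenylphosphonium chloride, COC(C)[P+](c1ccccc1)(c1ccccc1)c1ccccc1.[Cl-]; water, O
Why: Wittig olefination with the α-methoxyethylidene ylide followed by acid hydrolysis of the enol ether is a ketone-to-acetyl homologation, and the new C7 stereocenter, being α to the ketone, should equilibrate under the acidic conditions to the equatorial 7β-acetyl isomer of the trans-decalin.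

Step 12
Reactants: 15 (5R,7R,10R)-15-{[tert-butyl(diphenyl)silyl]oxy}-13-noreudesm-3-en-11-one
Product: 17 (5R,7R,10R)-15-{[tert-butyl(diphenyl)silyl]oxy}-13-noreudesma-3,11-dien-11-yl trifluoromethanesulfonate, via potassium enolate 16 (not isolated)
Conditions: KN(SiMe3)2, THF, −78 °C; then PhNTf2, −78 → 0 °C; aq. NH4Cl
Reagents that add atoms: N-phenylbis(trifluoromethanesulfonimide), O=S(=O)(N(c1ccccc1)S(=O)(=O)C(F)(F)F)C(F)(F)F
Why: Kinetic deprotonation with the bulky amide base should take place at the methyl group and not at the tertiary C7–H, so that O-triflation (enol triflate formation) gives the terminal enol triflate without loss of the C7 configuration.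

Step 13
Reactants: 17 (5R,7R,10R)-15-{[tert-butyl(diphenyl)silyl]oxy}-13-noreudesma-3,11-dien-11-yl trifluoromethanesulfonate
Product: 18 2-(trimethylsilyl)ethyl (5R,7R,10R)-15-{[tert-butyl(diphenyl)silyl]oxy}eudesma-3,11(13)-dien-12-oate
Conditions: Pd(OAc)2 (5 mol %), PPh3 (10 mol %), CO (1 atm), Me3SiCH2CH2OH, Et3N, DMF, 60 °C
Reagents that add atoms: carbon monoxide, [C-]#[O+]; 2-(trimethylsilyl)ethanol, C[Si](C)(C)CCO
Why: Palladium-catalysed alkoxycarbonylation of the enol triflate (oxidative addition, CO insertion, alcoholysis) turns C11–OTf into the acrylate C11(=CH2)–CO2R with the acid already in fluoride-labile form; no stereocenter is touched.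

Step 14
Reactants: 18 2-(trimethylsilyl)ethyl (5R,7R,10R)-15-{[tert-butyl(diphenyl)silyl]oxy}eudesma-3,11(13)-dien-12-oate
Product: 19 2-(trimethylsilyl)ethyl (5R,7R,10R)-15-hydroxyeudesma-3,11(13)-dien-12-oate
Conditions: HF·pyridine, pyridine, THF, 0 → 25 °C
Reagents that add atoms: none
Why: Desilylation with buffered HF·pyridine cleaves the Si–O bond of the primary silyl ether, while the 2-(trimethylsilyl)ethyl ester, which needs fluoride ion at its carbon-bound silicon, should survive.

Step 15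
Reactants: 20 tert-butyl(4-ethynylphenoxy)dimethylsilane
Product: 22 3-{4-[(tert-butyldimethylsilyl)oxy]phenyl}prop-2-ynoic acid, via lithium acetylide 21 (not isolated)
Conditions: n-BuLi, THF, −78 °C; then CO2; cold dilute aq. HCl
Reagents that add atoms: carbon dioxide, O=C=O
Why: Deprotonation of the terminal alkyne and carboxylation of the acetylide with CO2 gives the arylpropiolic acid; no stereo element is formed.

Step 16
Reactants: 22 3-{4-[(tert-butyldimethylsilyl)oxy]phenyl}prop-2-ynoic acid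
Product: 23 (2Z)-3-{4-[(tert-butyldimethylsilyl)oxy]phenyl}prop-2-enoic acid
Conditions: H2 (1 atm), Pd on CaCO3 poisoned with Pb(OAc)2, quinoline, EtOAc, 25 °C, dark
Reagents that add atoms: none
Why: Lindlar-type semi-hydrogenation delivers both hydrogens to the same face of the alkyne and so should give the Z alkene, with quinoline suppressing over-reduction.

Step 17
Reactants: 19 2-(trimethylsilyl)ethyl (5R,7R,10R)-15-hydroxyeudesma-3,11(13)-dien-12-oate; 23 (2Z)-3-{4-[(tert-butyldimethylsilyl)oxy]phenyl}prop-2-enoic acid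
Product: 24 2-(trimethylsilyl)ethyl (5R,7R,10R)-15-{[(2Z)-3-{4-[(tert-butyldimethylsilyl)oxy]phenyl}prop-2-enoyl]oxy}eudesma-3,11(13)-dien-12-oate
Conditions: PPh3, DIAD, THF, 0 °C, dark
Reagents that add atoms: none
Why: Mitsunobu esterification activates the primary allylic alcohol and not the acid, so the carboxylate of 23 displaces the oxyphosphonium group at C15 by SN2 and the Z alkene never meets an acyl-activating or strongly basic reagent.

Step 18
Reactants: 24 2-(trimethylsilyl)ethyl (5R,7R,10R)-15-{[(2Z)-3-{4-[(tert-butyldimethylsilyl)oxy]phenyl}prop-2-enoyl]oxy}eudesma-3,11(13)-dien-12-oate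
Product: 25 (5R,7R,10R)-15-{[(2Z)-3-(4-hydroxyphenyl)prop-2-enoyl]oxy}eudesma-3,11(13)-dien-12-oic acid (CNP0183482.1)
Conditions: Bu4NF (3 equiv), THF, 0 °C, dark; aq. NH4Cl
Reagents that add atoms: none
Why: Fluoride-induced desilylation cleaves the aryl silyl ether and, by attack at silicon with loss of ethene, the 2-(trimethylsilyl)ethyl ester in one operation, under conditions that should leave the allylic Z-cinnamate ester and the three stereocenters unchanged.

## Compound list

1 | 2-methylidenepropane-1,3-diol | C=C(CO)CO | starting material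
2 | 2-({[tert-butyl(diphenyl)silyl]oxy}methyl)prop-2-en-1-ol | C=C(CO)CO[Si](c1ccccc1)(c1ccccc1)C(C)(C)C | intermediate
3 | 2-({[tert-butyl(diphenyl)silyl]oxy}methyl)prop-2-enal | C=C(C=O)CO[Si](c1ccccc1)(c1ccccc1)C(C)(C)C | intermediate
4 | 2-(triphenyl-λ5-phosphanylidene)propanal | CC(C=O)=P(c1ccccc1)(c1ccccc1)c1ccccc1 | starting material
5 | (2E)-4-({[tert-butyl(diphenyl)silyl]oxy}methyl)-2-methylpenta-2,4-dienal | O=C/C(C)=C/C(=C)CO[Si](c1ccccc1)(c1ccccc1)C(C)(C)C | intermediate
6 | but-3-en-2-one | CC(=O)C=C | starting material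
7 | (buta-1,3-dien-2-yloxy)tri(propan-2-yl)silane | C=CC(=C)O[Si](C(C)C)(C(C)C)C(C)C | intermediate
8 | (1R,6S)-6-(3-{[tert-butyl(diphenyl)silyl]oxy}prop-1-en-2-yl)-1-methyl-4-{[tri(propan-2-yl)silyl]oxy}cyclohex-3-ene-1-carbaldehyde (CHO and 2-propenyl group trans) | CC(C)[Si](C(C)C)(C(C)C)OC1=CC[C@@](C)(C=O)[C@H](C(=C)CO[Si](c2ccccc2)(c2ccccc2)C(C)(C)C)C1 | intermediate
9 | 1-[(1R,6S)-6-(3-{[tert-butyl(diphenyl)silyl]oxy}prop-1-en-2-yl)-1-methyl-4-{[tri(propan-2-yl)silyl]oxy}cyclohex-3-en-1-yl]but-3-en-1-ol (both carbinol epimers) | CC(C)[Si](C(C)C)(C(C)C)OC1=CC[C@@](C)(C(O)CC=C)[C@H](C(=C)CO[Si](c2ccccc2)(c2ccccc2)C(C)(C)C)C1 | intermediate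
10 | O-{1-[(1R,6S)-6-(3-{[tert-butyl(diphenyl)silyl]oxy}prop-1-en-2-yl)-1-methyl-4-{[tri(propan-2-yl)silyl]oxy}cyclohex-3-en-1-yl]but-3-en-1-yl} 1H-imidazole-1-carbothioate (both epimers at the carbinol carbon) | CC(C)[Si](C(C)C)(C(C)C)OC1=CC[C@@](C)(C(OC(=S)n2ccnc2)CC=C)[C@H](C(=C)CO[Si](c2ccccc2)(c2ccccc2)C(C)(C)C)C1 | intermediate
11 | {[(4R,5R)-4-(but-3-en-1-yl)-5-(3-{[tert-butyl(diphenyl)silyl]oxy}prop-1-en-2-yl)-4-methylcyclohex-1-en-1-yl]oxy}tri(propan-2-yl)silane | CC(C)[Si](C(C)C)(C(C)C)OC1=CC[C@@](C)(CCC=C)[C@H](C(=C)CO[Si](c2ccccc2)(c2ccccc2)C(C)(C)C)C1 | intermediate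
12 | (5R,10R)-15-{[tert-butyl(diphenyl)silyl]oxy}-7-{[tri(propan-2-yl)silyl]oxy}-11,12,13-trinoreudesma-3,7-diene (trans-fused) | CC(C)[Si](C(C)C)(C(C)C)OC1=CC[C@@]2(C)CCC=C(CO[Si](c3ccccc3)(c3ccccc3)C(C)(C)C)[C@@H]2C1 | intermediate
13 | (5R,10R)-15-{[tert-butyl(diphenyl)silyl]oxy}-11,12,13-trinoreudesm-3-en-7-one | O=C1CC[C@@]2(C)CCC=C(CO[Si](c3ccccc3)(c3ccccc3)C(C)(C)C)[C@@H]2C1 | intermediate
14 | (5R,10R)-15-{[tert-butyl(diphenyl)silyl]oxy}-11-methoxy-13-noreudesma-3,7(11)-diene (E/Z mixture) | COC(C)=C1CC[C@@]2(C)CCC=C(CO[Si](c3ccccc3)(c3ccccc3)C(C)(C)C)[C@@H]2C1 | intermediate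
15 | (5R,7R,10R)-15-{[tert-butyl(diphenyl)silyl]oxy}-13-noreudesm-3-en-11-one (7β-acetyl) | CC(=O)[C@@H]1CC[C@@]2(C)CCC=C(CO[Si](c3ccccc3)(c3ccccc3)C(C)(C)C)[C@@H]2C1 | intermediate
16 | potassium (5R,7R,10R)-15-{[tert-butyl(diphenyl)silyl]oxy}-13-noreudesma-3,11-dien-11-olate | C=C([O-])[C@@H]1CC[C@@]2(C)CCC=C(CO[Si](c3ccccc3)(c3ccccc3)C(C)(C)C)[C@@H]2C1.[K+] | intermediate
17 | (5R,7R,10R)-15-{[tert-butyl(diphenyl)silyl]oxy}-13-noreudesma-3,11-dien-11-yl trifluoromethanesulfonate | C=C(OS(=O)(=O)C(F)(F)F)[C@@H]1CC[C@@]2(C)CCC=C(CO[Si](c3ccccc3)(c3ccccc3)C(C)(C)C)[C@@H]2C1 | intermediate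
18 | 2-(trimethylsilyl)ethyl (5R,7R,10R)-15-{[tert-butyl(diphenyl)silyl]oxy}eudesma-3,11(13)-dien-12-oate | C=C(C(=O)OCC[Si](C)(C)C)[C@@H]1CC[C@@]2(C)CCC=C(CO[Si](c3ccccc3)(c3ccccc3)C(C)(C)C)[C@@H]2C1 | intermediate
19 | 2-(trimethylsilyl)ethyl (5R,7R,10R)-15-hydroxyeudesma-3,11(13)-dien-12-oate | C=C(C(=O)OCC[Si](C)(C)C)[C@@H]1CC[C@@]2(C)CCC=C(CO)[C@@H]2C1 | intermediate
20 | tert-butyl(4-ethynylphenoxy)dimethylsilane | C#Cc1ccc(O[Si](C)(C)C(C)(C)C)cc1 | starting material
21 | ({4-[(tert-butyldimethylsilyl)oxy]phenyl}ethynyl)lithium | [Li]C#Cc1ccc(O[Si](C)(C)C(C)(C)C)cc1 | intermediate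
22 | 3-{4-[(tert-butyldimethylsilyl)oxy]phenyl}prop-2-ynoic acid | OC(=O)C#Cc1ccc(O[Si](C)(C)C(C)(C)C)cc1 | intermediate
23 | (2Z)-3-{4-[(tert-butyldimethylsilyl)oxy]phenyl}prop-2-enoic acid | OC(=O)/C=C\c1ccc(O[Si](C)(C)C(C)(C)C)cc1 | intermediate
24 | 2-(trimethylsilyl)ethyl (5R,7R,10R)-15-{[(2Z)-3-{4-[(tert-butyldimethylsilyl)oxy]phenyl}prop-2-enoyl]oxy}eudesma-3,11(13)-dien-12-oate | C=C(C(=O)OCC[Si](C)(C)C)[C@@H]1CC[C@@]2(C)CCC=C(COC(=O)/C=C\c3ccc(O[Si](C)(C)C(C)(C)C)cc3)[C@@H]2C1 | intermediate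
25 | (5R,7R,10R)-15-{[(2Z)-3-(4-hydroxyphenyl)prop-2-enoyl]oxy}eudesma-3,11(13)-dien-12-oic acid (CNP0183482.1) | C=C(C(=O)O)[C@@H]1CC[C@@]2(C)CCC=C(COC(=O)/C=C\c3ccc(O)cc3)[C@@H]2C1 | target

## Step count and risks

Total step count: 18. Longest linear sequence: 15 steps (steps 1–3, 5–14, 17 and 18).

Steps most likely to fail:

Step 5. The diene may add across, or in a conjugate sense to, the remote 1,1-disubstituted alkene of the dienal instead of the formyl-bound α,β-bond, and facial discrimination may be weak for this β-branched enal. The fallback removes the remote alkene before the cycloaddition and restores it afterwards. Setting out from 5, Lemieux–Johnson cleavage (OsO4 cat., NaIO4, 2,6-lutidine, dioxane/H2O) of the more electron-rich terminal alkene should give keto enal F1, a doubly activated dienophile with no second alkene. Its cycloaddition with 7 under the catalysis of step 5 (C6 again bonds to C5, the carbon β to the formyl group and the less hindered one) should give keto aldehyde F2. Methylenation of both carbonyl groups with salt-free Ph3P=CH2 (THF, −78 → 0 °C, to keep C5 from epimerising) gives triene F3. Hydroboration of its monosubstituted vinyl group with 9-BBN gives alkylborane F4, and B-alkyl Suzuki–Miyaura coupling with vinyl bromide (Pd(dppf)Cl2, K3PO4, THF/H2O) comes back to the route at 11.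

Step 8 (with step 7). Thioacylation of the hindered neopentylic carbinol may be incomplete, and the C1 radical may be diverted by hydrogen-atom transfer from allylic positions before it is reduced. The fallback is an ionic deoxygenation through the ketone. Setting out from 9, Dess–Martin periodinane oxidation (NaHCO3, CH2Cl2) gives allyl ketone F5, condensation with 4-methylbenzenesulfonohydrazide (EtOH, 40 °C) gives tosylhydrazone F6, and reduction with catecholborane followed by NaOAc·3H2O (CHCl3, 0 → 60 °C), with loss of dinitrogen and sulfinate, comes back to the route at 11.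

Step 18. Basic fluoride generates the 4-oxidocinnamate, which may isomerise from Z to E, and it may also cleave the allylic ester. The fallback unveils the acid by oxidation and ends with acidic fluoride. Setting out from 17, palladium-catalysed reductive carbonylation (Pd(PPh3)4, CO, Bu3SnH, THF, 50 °C) gives enal F7 and HF·pyridine gives hydroxy enal F8. Mitsunobu esterification with 23 (PPh3, DIAD, THF, 0 °C) gives ester F9, and Pinnick oxidation (NaClO2, NaH2PO4, 2-methylbut-2-ene, t-BuOH/H2O) gives silyl-protected acid F10. Removal of the aryl silyl ether with HF·pyridine, under which no phenoxide is formed, comes back to the route at 25.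

## Further compounds

F1 | step 5 | (2E)-5-{[tert-butyl(diphenyl)silyl]oxy}-2-methyl-4-oxopent-2-enal | O=C/C(C)=C/C(=O)CO[Si](c1ccccc1)(c1ccccc1)C(C)(C)C
F2 | step 5 | (1R,6R)-6-({[tert-butyl(diphenyl)silyl]oxy}acetyl)-1-methyl-4-{[tri(propan-2-yl)silyl]oxy}cyclohex-3-ene-1-carbaldehyde | CC(C)[Si](C(C)C)(C(C)C)OC1=CC[C@@](C)(C=O)[C@H](C(=O)CO[Si](c2ccccc2)(c2ccccc2)C(C)(C)C)C1
F3 | step 5 | {[(4S,5R)-5-(3-{[tert-butyl(diphenyl)silyl]oxy}prop-1-en-2-yl)-4-ethenyl-4-methylcyclohex-1-en-1-yl]oxy}tri(propan-2-yl)silane | CC(C)[Si](C(C)C)(C(C)C)OC1=CC[C@@](C)(C=C)[C@H](C(=C)CO[Si](c2ccccc2)(c2ccccc2)C(C)(C)C)C1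
F4 | step 5 | 9-{2-[(1R,6R)-6-(3-{[tert-butyl(diphenyl)silyl]oxy}prop-1-en-2-yl)-1-methyl-4-{[tri(propan-2-yl)silyl]oxy}cyclohex-3-en-1-yl]ethyl}-9-borabicyclo[3.3.1]nonane | CC(C)[Si](C(C)C)(C(C)C)OC1=CC[C@@](C)(CCB2C3CCCC2CCC3)[C@H](C(=C)CO[Si](c4ccccc4)(c4ccccc4)C(C)(C)C)C1
F5 | step 8 | 1-[(1R,6S)-6-(3-{[tert-butyl(diphenyl)silyl]oxy}prop-1-en-2-yl)-1-methyl-4-{[tri(propan-2-yl)silyl]oxy}cyclohex-3-en-1-yl]but-3-en-1-one | CC(C)[Si](C(C)C)(C(C)C)OC1=CC[C@@](C)(C(=O)CC=C)[C@H](C(=C)CO[Si](c2ccccc2)(c2ccccc2)C(C)(C)C)C1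
F6 | step 8 | N'-{1-[(1R,6R)-6-(3-{[tert-butyl(diphenyl)silyl]oxy}prop-1-en-2-yl)-1-methyl-4-{[tri(propan-2-yl)silyl]oxy}cyclohex-3-en-1-yl]but-3-en-1-ylidene}-4-methylbenzenesulfonohydrazide | CC(C)[Si](C(C)C)(C(C)C)OC1=CC[C@@](C)(C(CC=C)=NNS(=O)(=O)c2ccc(C)cc2)[C@H](C(=C)CO[Si](c2ccccc2)(c2ccccc2)C(C)(C)C)C1
F7 | step 18 | (5R,7R,10R)-15-{[tert-butyl(diphenyl)silyl]oxy}eudesma-3,11(13)-dien-12-al | C=C(C=O)[C@@H]1CC[C@@]2(C)CCC=C(CO[Si](c3ccccc3)(c3ccccc3)C(C)(C)C)[C@@H]2C1
F8 | step 18 | (5R,7R,10R)-15-hydroxyeudesma-3,11(13)-dien-12-al | C=C(C=O)[C@@H]1CC[C@@]2(C)CCC=C(CO)[C@@H]2C1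
F9 | step 18 | (5R,7R,10R)-12-oxoeudesma-3,11(13)-dien-15-yl (2Z)-3-{4-[(tert-butyldimethylsilyl)oxy]phenyl}prop-2-enoate | C=C(C=O)[C@@H]1CC[C@@]2(C)CCC=C(COC(=O)/C=C\c3ccc(O[Si](C)(C)C(C)(C)C)cc3)[C@@H]2C1
F10 | step 18 | (5R,7R,10R)-15-{[(2Z)-3-{4-[(tert-butyldimethylsilyl)oxy]phenyl}prop-2-enoyl]oxy}eudesma-3,11(13)-dien-12-oic acid | C=C(C(=O)O)[C@@H]1CC[C@@]2(C)CCC=C(COC(=O)/C=C\c3ccc(O[Si](C)(C)C(C)(C)C)cc3)[C@@H]2C1
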